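**Retrosynthetic overview** (side-chain carbons are C1' at the benzylic CH2 to C11' at the carbinol carbon)
1. No ring is formed: the arene is bought as 2,4-dihydroxy-6-methylbenzaldehyde, which fixes where the chain sits.
2. C1'–C2' (last bond): the derived hydroxymethyl-resorcinol, as its quinone methide, is alkenylated by an (E)-alkenyltrifluoroborate with no protecting groups.
3. C5'–C6' (key step): nickel-electrocatalytic decarboxylative alkenylation joins pent-4-ynoic acid, as its redox-active ester, to the chiral (E)-vinyl iodide.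
4. Both E-trisubstituted alkenes come from zirconium-catalysed methylalumination of terminal alkynes; C6' comes from an Ohira–Bestmann homologation.
5. The C10' stereocentre is bought in (R)-5-oxotetrahydrofuran-2-carboxylic acid (D-glutamic acid series); MeMgBr builds the gem-dimethyl carbinol.

Assumption: the target SMILES is read as (10'R), and (R)-5-oxotetrahydrofuran-2-carboxylic acid (the diazotisation product of D-glutamic acid) is taken as a catalogue compound.

**Route**

Step 1
Reactants: 1 (2R)-5-oxotetrahydrofuran-2-carboxylic acid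
Product: 2 ethyl (2R)-5-oxotetrahydrofuran-2-carboxylate
Conditions: EtOH (5 equiv), TsOH·H2O (2 mol %), toluene, reflux (Dean–Stark); bulb-to-bulb distillation
Reagents that add atoms: ethanol CCO
Why: Acid-catalysed Fischer esterification with azeotropic water removal; no base is present, so the alpha-oxygenated stereocentre bought in 1 is not epimerised.

Step 2
Reactants: 2 ethyl (2R)-5-oxotetrahydrofuran-2-carboxylate
Product: 4 (5R)-5-(2-hydroxypropan-2-yl)dihydrofuran-2(3H)-one, via methyl ketone 3 (not isolated)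
Conditions: MeMgBr (2.1 equiv), THF, −78 to −40 °C; aq. NH4Cl
Reagents that add atoms: methylmagnesium bromide C[Mg]Br
Why: Double Grignard addition at the alpha-alkoxy-activated exocyclic ester (ketone 3 reacts faster than either ester and the lactone is spared at −78 °C with 2.1 equiv); the stereocentre is not touched, and any alkoxide-driven change of lactone ring size is harmless because step 3 opens the lactone anyway.

Step 3
Reactants: 4 (5R)-5-(2-hydroxypropan-2-yl)dihydrofuran-2(3H)-one
Product: 6 (3R)-2-methylhept-6-yne-2,3-diol, via lactol 5 (not isolated)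
Conditions: i-Bu2AlH (2.2 equiv), CH2Cl2, −78 °C; then MeOH, K2CO3 (3 equiv), dimethyl (1-diazo-2-oxopropyl)phosphonate (1.6 equiv), −78 °C to rt, 16 h
Reagents that add atoms: dimethyl (1-diazo-2-oxopropyl)phosphonate CC(=O)C(=[N+]=[N-])P(=O)(OC)OC
Why: Half-reduction of the lactone to lactol 5, then Seyferth–Gilbert homologation (Ohira–Bestmann variant) on its open hydroxy-aldehyde form gives the terminal alkyne under K2CO3/MeOH, which cannot epimerise the remote carbinol centre.

Step 4
Reactants: 6 (3R)-2-methylhept-6-yne-2,3-diol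
Product: 8 (3R,6E)-7-iodo-2,6-dimethylhept-6-ene-2,3-diol, via alkenylalane 7 (not isolated)
Conditions: AlMe3 (4.5 equiv), Cp2ZrCl2 (0.3 equiv), CH2Cl2, 0 °C to rt, 16 h; then I2 (1.4 equiv), THF, −30 to 0 °C
Reagents that add atoms: trimethylaluminium C[Al](C)C; iodine [I][I]
Why: Negishi zirconium-catalysed methylalumination adds CH3 and Al syn across the terminal alkyne (methyl to the internal carbon) and stereoretentive iodinolysis fixes the E-trisubstituted alkene, the diol riding through as its aluminium alkoxide.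

Step 5
Reactants: 8 (3R,6E)-7-iodo-2,6-dimethylhept-6-ene-2,3-diol; 9 pent-4-ynoic acid
Product: 11 (3R,6E)-2,6-dimethylundec-6-en-10-yne-2,3-diol, via redox-active ester 10 (not isolated)
Conditions: 9 (2 equiv), N-hydroxyphthalimide (2 equiv), N,N'-diisopropylcarbodiimide (2 equiv), DMAP (5 mol %), DMF, rt, 2 h; then 8 (1 equiv), NiCl2·6H2O (20 mol %), 2,2'-bipyridine (20 mol %), AgNO3 (30 mol %), undivided cell, Mg anode/RVC cathode, 10 mA constant current, 2.5 F/mol, rt
Reagents that add atoms: none
Why: Nickel-electrocatalytic decarboxylative alkenylation (reductive cross-electrophile coupling): cathodic reduction turns ester 10 into the but-3-ynyl radical, which is captured by the alkenylnickel species formed by stereoretentive oxidative addition of the C(sp2)–I bond of 8, so C5'–C6' forms with the E geometry intact and the free hydroxyls tolerated.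

Step 6
Reactants: 11 (3R,6E)-2,6-dimethylundec-6-en-10-yne-2,3-diol
Product: 14 potassium trifluoro[(1E,5E,9R)-9,10-dihydroxy-2,6,10-trimethylundeca-1,5-dien-1-yl]borate, via alkenylalane 12 (not isolated), via pinacol boronate 13 (not isolated)
Conditions: AlMe3 (4.5 equiv), Cp2ZrCl2 (0.5 equiv), CH2Cl2, rt, 16 h; volatiles removed in vacuo; 2-methoxy-4,4,5,5-tetramethyl-1,3,2-dioxaborolane (3 equiv), THF, 0 °C to rt; then aq. KHF2 (10 equiv), MeOH, rt; acetone extraction, precipitation with Et2O
Reagents that add atoms: trimethylaluminium C[Al](C)C; 2-methoxy-4,4,5,5-tetramethyl-1,3,2-dioxaborolane COB1OC(C)(C)C(C)(C)O1; potassium hydrogen difluoride [K+].[F-].F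
Why: A second Negishi methylalumination sets the C2'=C3' E-alkene, aluminium-to-boron transmetalation with the alkoxyborane goes with retention, and KHF2 converts the boronate into the bench-stable trifluoroborate while hydrolysing all O–Al and O–B bonds of the diol.

Step 7
Reactants: 15 2,4-dihydroxy-6-methylbenzaldehyde
Product: 16 4-(hydroxymethyl)-5-methylbenzene-1,3-diol
Conditions: NaBH4 (1.5 equiv), THF/EtOH 4:1, −10 °C, 30 min; pH 7 phosphate buffer (KH2PO4/K2HPO4) quench at 0 °C; EtOAc extraction; used the same day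
Reagents that add atoms: none
Why: Borohydride reduction of the aryl aldehyde at low temperature with a neutral quench stops at the benzylic alcohol before quinone-methide formation can cause over-reduction or self-condensation.

Step 8
Reactants: 14 potassium trifluoro[(1E,5E,9R)-9,10-dihydroxy-2,6,10-trimethylundeca-1,5-dien-1-yl]borate; 16 4-(hydroxymethyl)-5-methylbenzene-1,3-diol
Product: 18 4-[(2E,6E,10R)-10,11-dihydroxy-3,7,11-trimethyldodeca-2,6-dien-1-yl]-5-methylbenzene-1,3-diol, via quinone methide 17 (not isolated)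
Conditions: 14 (1.2 equiv) in MeCN/0.2 M KH2PO4–K2HPO4 buffer (pH 5.8) 2:1, 45 °C, Ar; 16 (1.0 equiv) in MeCN added over 6 h by syringe pump, then 6 h; EtOAc extraction (excess 14 recovered from the aqueous phase)
Reagents that add atoms: none
Why: Proposed new method: activator-free dehydrative 1,4-alkenylation of an unprotected hydroxymethyl-resorcinol by a potassium alkenyltrifluoroborate – 16, whose benzylic C–O bond is activated by both an ortho and a para OH, ionises on its own in warm buffered aqueous MeCN to quinone methide 17, whose only electrophilic site is the exocyclic CH2 (so the aryl–C1' regiochemistry is fixed by the bought aldehyde), and this carbon is attacked by the boron-bearing carbon of 14 to give a tertiary beta-borato cation that loses BF3 (as [BF3OH]−) faster than it can rotate, so C1'–C2' forms with the E geometry retained; slow addition of 16 and pH 5.8 (phenols un-ionised) are meant to keep the trifluoroborate, the best pi-nucleophile present, ahead of arene self-condensation, and no strong acid is present to close a chroman or start polyene cyclisation; the closest known reaction types are the biphenol- or acid-promoted conjugate addition of alkenylboron reagents to o-quinone methides (Petasis-type) and the acid-catalysed substitution of benzhydrols by alkenyltrifluoroborates, neither shown without an activator on a free 2,4-dihydroxybenzyl alcohol.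

**Compound list**
1 | (2R)-5-oxotetrahydrofuran-2-carboxylic acid | O=C(O)[C@H]1CCC(=O)O1 | starting material
2 | ethyl (2R)-5-oxotetrahydrofuran-2-carboxylate | CCOC(=O)[C@H]1CCC(=O)O1 | intermediate
3 | (5R)-5-acetyldihydrofuran-2(3H)-one | CC(=O)[C@H]1CCC(=O)O1 | intermediate
4 | (5R)-5-(2-hydroxypropan-2-yl)dihydrofuran-2(3H)-one | CC(C)(O)[C@H]1CCC(=O)O1 | intermediate
5 | (5R)-5-(2-hydroxypropan-2-yl)tetrahydrofuran-2-ol (lactol, both anomers) | CC(C)(O)[C@H]1CCC(O)O1 | intermediate
6 | (3R)-2-methylhept-6-yne-2,3-diol | C#CCC[C@@H](O)C(C)(C)O | intermediate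
7 | dimethyl[(1E,5R)-5,6-bis(dimethylalumanyloxy)-2,6-dimethylhept-1-en-1-yl]alumane | C[Al](C)/C=C(\C)CC[C@@H](O[Al](C)C)C(C)(C)O[Al](C)C | intermediate
8 | (3R,6E)-7-iodo-2,6-dimethylhept-6-ene-2,3-diol | I/C=C(\C)CC[C@@H](O)C(C)(C)O | intermediate
9 | pent-4-ynoic acid | C#CCCC(=O)O | starting material
10 | 1,3-dioxoisoindolin-2-yl pent-4-ynoate | C#CCCC(=O)ON1C(=O)c2ccccc2C1=O | intermediate
11 | (3R,6E)-2,6-dimethylundec-6-en-10-yne-2,3-diol | C#CCC/C=C(\C)CC[C@@H](O)C(C)(C)O | intermediate
12 | dimethyl[(1E,5E,9R)-9,10-bis(dimethylalumanyloxy)-2,6,10-trimethylundeca-1,5-dien-1-yl]alumane | C[Al](C)/C=C(\C)CC/C=C(\C)CC[C@@H](O[Al](C)C)C(C)(C)O[Al](C)C | intermediate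
13 | 2-[(1E,5E,9R)-9,10-bis(dimethylalumanyloxy)-2,6,10-trimethylundeca-1,5-dien-1-yl]-4,4,5,5-tetramethyl-1,3,2-dioxaborolane | CC1(C)OB(/C=C(\C)CC/C=C(\C)CC[C@@H](O[Al](C)C)C(C)(C)O[Al](C)C)OC1(C)C | intermediate
14 | potassium trifluoro[(1E,5E,9R)-9,10-dihydroxy-2,6,10-trimethylundeca-1,5-dien-1-yl]borate | [K+].F[B-](F)(F)/C=C(\C)CC/C=C(\C)CC[C@@H](O)C(C)(C)O | intermediate
15 | 2,4-dihydroxy-6-methylbenzaldehyde | Cc1cc(O)cc(O)c1C=O | starting material
16 | 4-(hydroxymethyl)-5-methylbenzene-1,3-diol | Cc1cc(O)cc(O)c1CO | intermediate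
17 | 3-hydroxy-5-methyl-6-methylidenecyclohexa-2,4-dien-1-one | C=C1C(C)=CC(O)=CC1=O | intermediate
18 | 4-[(2E,6E,10R)-10,11-dihydroxy-3,7,11-trimethyldodeca-2,6-dien-1-yl]-5-methylbenzene-1,3-diol (CNP0226583.2) | C/C(=C\Cc1c(C)cc(O)cc1O)CC/C=C(\C)CC[C@@H](O)C(C)(C)O | target

**Step count and risks**

Total steps: 8 (steps 1–6 on the chain, step 7 on the arene, step 8 the union).
Longest linear sequence: 7 (steps 1, 2, 3, 4, 5, 6, 8, from 1).

The three steps most likely to fail:

Step 8 (the proposed new step). Risks are self-condensation of 16 or benzylation of the product by 17, slow ionisation at pH 5.8, and hydrolysis of 14 before capture. The fallback uses only known chemistry; it sets out from 11 and comes back at 18. Aldehyde 15 is silylated (TBSCl, imidazole, DMF, rt) to 2,4-bis(tert-butyldimethylsilyloxy)-6-methylbenzaldehyde F1. This is reduced (NaBH4, MeOH, 0 °C) to [2,4-bis(tert-butyldimethylsilyloxy)-6-methylphenyl]methanol F2 and converted (MsCl, Et3N, LiCl, THF, 0 °C) into 2,4-bis(tert-butyldimethylsilyloxy)-6-methylbenzyl chloride F3. Alkenylalane 12, made from 11 exactly as in step 6 and freed from excess AlMe3 in vacuo, is cross-coupled with F3 (Pd(PPh3)4 5 mol %, THF, rt; the established palladium-catalysed alkenylalane–benzyl halide coupling). This gives (3R,6E,10E)-12-[2,4-bis(tert-butyldimethylsilyloxy)-6-methylphenyl]-2,6,10-trimethyldodeca-6,10-diene-2,3-diol F4, and TBAF (THF, 0 °C) then gives 18.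

Step 5. Risks are the free terminal alkyne of 10 under nickel/silver (alkyne insertion, acetylide formation), the in-situ ester activation, and protodeiodination of 8. The fallback sets out from 8 and comes back at 11. 4-Bromo-1-(trimethylsilyl)but-1-yne is converted with Zn dust/LiCl (THF, 40 °C) into [4-(trimethylsilyl)but-3-yn-1-yl]zinc bromide F5. F5 (3 equiv, slow addition) is coupled with 8 in a palladium-catalysed Negishi alkyl–alkenyl coupling (Pd(PPh3)4 5 mol %, THF, rt) to (3R,6E)-2,6-dimethyl-11-(trimethylsilyl)undec-6-en-10-yne-2,3-diol F6. K2CO3 in MeOH removes the silyl group to give 11.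

Step 6. Risks are incomplete aluminium-to-boron transfer in the presence of the aluminium diolate, competing methyl transfer, and isolation of a very polar salt. The fallback sets out from 11 and comes back at 14. 11 is carboaluminated to 12 and iodinated exactly as in step 4 to (3R,6E,10E)-11-iodo-2,6,10-trimethylundeca-6,10-diene-2,3-diol F7. Miyaura borylation (B2pin2, PdCl2(PPh3)2 3 mol %, PPh3, KOPh, toluene, 50 °C) gives the isolated (3R,6E,10E)-2,6,10-trimethyl-11-(4,4,5,5-tetramethyl-1,3,2-dioxaborolan-2-yl)undeca-6,10-diene-2,3-diol F8. Aqueous KHF2 in MeOH converts F8 into 14.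

**Further compounds**
F1 | step 8 | 2,4-bis(tert-butyldimethylsilyloxy)-6-methylbenzaldehyde | Cc1cc(O[Si](C)(C)C(C)(C)C)cc(O[Si](C)(C)C(C)(C)C)c1C=O
F2 | step 8 | [2,4-bis(tert-butyldimethylsilyloxy)-6-methylphenyl]methanol | Cc1cc(O[Si](C)(C)C(C)(C)C)cc(O[Si](C)(C)C(C)(C)C)c1CO
F3 | step 8 | 2,4-bis(tert-butyldimethylsilyloxy)-6-methylbenzyl chloride | Cc1cc(O[Si](C)(C)C(C)(C)C)cc(O[Si](C)(C)C(C)(C)C)c1CCl
F4 | step 8 | (3R,6E,10E)-12-[2,4-bis(tert-butyldimethylsilyloxy)-6-methylphenyl]-2,6,10-trimethyldodeca-6,10-diene-2,3-diol | C/C(=C\Cc1c(C)cc(O[Si](C)(C)C(C)(C)C)cc1O[Si](C)(C)C(C)(C)C)CC/C=C(\C)CC[C@@H](O)C(C)(C)O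
F5 | step 5 | [4-(trimethylsilyl)but-3-yn-1-yl]zinc bromide | C[Si](C)(C)C#CCC[Zn]Br
F6 | step 5 | (3R,6E)-2,6-dimethyl-11-(trimethylsilyl)undec-6-en-10-yne-2,3-diol | C[Si](C)(C)C#CCC/C=C(\C)CC[C@@H](O)C(C)(C)O
F7 | step 6 | (3R,6E,10E)-11-iodo-2,6,10-trimethylundeca-6,10-diene-2,3-diol | I/C=C(\C)CC/C=C(\C)CC[C@@H](O)C(C)(C)O
F8 | step 6 | (3R,6E,10E)-2,6,10-trimethyl-11-(4,4,5,5-tetramethyl-1,3,2-dioxaborolan-2-yl)undeca-6,10-diene-2,3-diol | CC1(C)OB(/C=C(\C)CC/C=C(\C)CC[C@@H](O)C(C)(C)O)OC1(C)C
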